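**Plan**

- Retrosynthetic cuts, in order: the C14=C15 enol ether (back to a lactol); the C7 ketone and C8 acetate (back to a C7=C8 alkene through its epoxide); the C11–C12 single bond (back to an alkene); the O–C9 bond of the oxolane (back to a C12–C13 oxirane); C12=C13 (Horner–Wadsworth–Emmons); this leaves a dienal made from (+)-sclareolide.
- Forward order: decalin bought; C7=C8/C9=C11 dienal; side chain joined at C12; oxirane on C12–C13; oxolane by ring expansion; ring-B oxidation; dihydrofuran last.
- Enabling feature: in the oxolane O–C9–C11–C12–C13 the oxygen sits between two fully substituted carbons joined by a bare C11–C12 bridge. It is therefore the dihydro form of a 2,5-dihydrofuran, the isomer of a C12–C13 oxirane that carries a C9=C11 alkene. The ring-B oxygens at C7/C8 map onto a C7=C8 alkene, which extends that alkene to a diene and makes C9 the hydrogen-free centre of a pentadienyl cation.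
- Stereochemistry: C5 and C10 come with sclareolide; C13 is set by Sharpless asymmetric epoxidation (reagent control); C9 by substrate control in the ring expansion; C8 by substrate-controlled epoxidation and trans-diaxial acetolysis.

Key step: step 8

Remark: locants follow labdane numbering (C1–C20); α is the face opposite the C10 methyl group, and the α-face course of the epoxidation in step 10 is assumed.

**Route**

Step 1
Reactants: 1 (+)-sclareolide
Product: 3 9(11)-dehydrosclareolide, via 11α-phenylselanylsclareolide 2 (not isolated)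
Conditions: LDA, THF, −78 °C; PhSeBr; then 30% H2O2, pyridine, CH2Cl2, 0 °C → rt
Reagents that add atoms: none
Why: The lactone enolate should be selenenylated at C11 from the α-face, anti to the C10 methyl, and the selenoxide then eliminates syn toward H-9, the only β-hydrogen, to give the butenolide (selenoxide elimination).

Step 2
Reactants: 3 9(11)-dehydrosclareolide
Product: 5 (9(11)E)-13,14,15,16-tetranorlabda-7,9(11)-dien-12-al, via lactol 4 (not isolated)
Conditions: DIBAL-H (1.1 equiv), CH2Cl2, −78 °C; then PPTS (cat.), benzene, 50 °C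
Reagents that add atoms: none
Why: DIBAL-H reduces the butenolide to the lactol (1,2-reduction), and mild acid then opens it to the γ-hydroxy enal and removes the tertiary allylic C8 hydroxyl by E1 dehydration toward C7, the conjugated endocyclic diene being the thermodynamic product.

Step 3
Reactants: 6 triethyl phosphonoacetate; 7 bromoacetaldehyde dimethyl acetal
Product: 8 ethyl 2-(diethoxyphosphoryl)-4,4-dimethoxybutanoate
Conditions: NaH, DMF, 0 °C; then 7, NaI (cat.), 80 °C
Reagents that add atoms: none
Why: C-alkylation of the phosphonoacetate sodium enolate by the primary bromide (SN2, helped by in situ Finkelstein exchange); the new stereocentre is racemic and becomes sp2 in step 4.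

Step 4
Reactants: 5 dienal; 8 phosphonate
Product: 9 ethyl (9(11)E,12E)-15,15-dimethoxylabda-7,9(11),12-trien-16-oate
Conditions: NaH, THF, 0 °C → rt
Reagents that add atoms: none
Why: Horner–Wadsworth–Emmons olefination of the unhindered aldehyde should place the ester mainly trans to the dienyl group (12E); a minor 12Z isomer would converge in step 8, where C12 loses its configuration.

Step 5
Reactants: 9 trienoate
Product: 10 (9(11)E,12E)-15,15-dimethoxylabda-7,9(11),12-trien-16-ol
Conditions: DIBAL-H (2.5 equiv), CH2Cl2, −78 °C; Rochelle salt work-up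
Reagents that add atoms: none
Why: DIBAL-H reduces the conjugated ester to the allylic alcohol (1,2-reduction) without touching the acetal or the diene.

Step 6
Reactants: 10 trienol
Product: 11 (12R,13R)-12,13-epoxy-15,15-dimethoxylabda-7,9(11)-dien-16-ol
Conditions: Ti(OiPr)4 (10 mol %), D-(−)-diethyl tartrate (12 mol %), t-BuOOH, 4 Å MS, CH2Cl2, −25 °C
Reagents that add atoms: tert-butyl hydroperoxide, CC(C)(C)OO
Why: Sharpless asymmetric epoxidation of the (E)-2,3-disubstituted allylic alcohol; D-(−)-tartrate should deliver oxygen to the face that gives (12R,13R), so C13 is set by reagent control, and the diene, which has no directing hydroxyl, is left alone.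

Step 7
Reactants: 11 epoxy alcohol
Product: 12 (12R,13R)-16-(tert-butyldimethylsilyloxy)-12,13-epoxy-15,15-dimethoxylabda-7,9(11)-diene
Conditions: TBSCl, imidazole, DMF, 0 °C → rt
Reagents that add atoms: tert-butyldimethylsilyl chloride, CC(C)(C)[Si](C)(C)Cl
Why: Imidazole-promoted silylation masks the primary hydroxyl so that it can neither bind the Lewis acid nor trap the cation in step 8.

Step 8
Reactants: 12 silylated dienyl oxirane
Product: 13 (13S)-16-(tert-butyldimethylsilyloxy)-9α,13-epoxy-15,15-dimethoxylabda-7,11-diene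
Conditions: Cu(hfacac)2 (5 mol %), toluene, 150 °C, sealed tube
Reagents that add atoms: none
Why: Cu(II) acts as a Lewis acid on the oxirane oxygen, and the allylic C12–O bond ionises to a copper alkoxide on C13 and a pentadienyl cation over C12–C11–C9–C8–C7 (equivalently a Cu(III) allyl), which recombines by C–O bond formation at C9. The closest known reaction type is the Cu(hfacac)2-catalysed rearrangement of 2-vinyl oxiranes to 2,5-dihydrofurans. The oxolane (O, C13, C12, C11, C9) closes by attack of the C13 alkoxide on the distal allyl terminus C9 (ionisation–recombination, formally a 1,3-oxygen shift with 3 → 5 ring expansion). The C13–O bond is never broken, so the configuration from step 6 is carried over; the new C9 centre is set by substrate control, because the alkoxide should add axially to the planar C9 from the α-face, anti to the axial C10 methyl, which leaves C11 equatorial. The step needs closure at C9 in preference to closure at C7 (oxepine) and to proton loss; the five-membered transition state, the absence of hydrogens on C8 and C10 and the non-basic medium should secure this. Both C12 epimers and both alkene geometries of the precursor converge, because C11 and C12 become the ring alkene.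

Step 9
Reactants: 13 dihydrofuran
Product: 14 (13R)-16-(tert-butyldimethylsilyloxy)-9α,13-epoxy-15,15-dimethoxylabd-7-ene
Conditions: H2 (1 atm), 5% Rh/Al2O3, EtOAc, rt
Reagents that add atoms: none
Why: Heterogeneous hydrogenation should saturate the cis-disubstituted C11=C12 alkene much faster than the trisubstituted C7=C8 alkene, and rhodium on alumina keeps hydrogenolysis of the allylic C–O bonds low.

Step 10
Reactants: 14 alkene
Product: 15 (13R)-16-(tert-butyldimethylsilyloxy)-7α,8α:9α,13-diepoxy-15,15-dimethoxylabdane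
Conditions: mCPBA, CH2Cl2, 0 °C
Reagents that add atoms: 3-chloroperoxybenzoic acid, OOC(=O)c1cccc(Cl)c1
Why: Prilezhaev epoxidation of the only alkene left; the peracid should approach the α-face, anti to the axial C10 methyl group.

Step 11
Reactants: 15 epoxide
Product: 16 (13R)-8β-acetoxy-16-(tert-butyldimethylsilyloxy)-9α,13-epoxy-15,15-dimethoxylabdan-7α-ol
Conditions: glacial AcOH, NaOAc (buffer), 45 °C
Reagents that add atoms: acetic acid, CC(=O)O
Why: Acid-catalysed trans-diaxial (Fürst–Plattner) epoxide opening: acetic acid attacks the tertiary C8 from the β-face with inversion, which installs the axial 8β-acetate and leaves the axial 7α-hydroxyl.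

Step 12
Reactants: 16 hydroxy acetate
Product: 17 (13R)-8β-acetoxy-16-(tert-butyldimethylsilyloxy)-9α,13-epoxy-15,15-dimethoxylabdan-7-one
Conditions: TPAP (5 mol %), NMO, 4 Å MS, CH2Cl2, rt
Reagents that add atoms: none
Why: Ley–Griffith oxidation of the secondary alcohol under neutral conditions; the tertiary acetate, the acetal and the silyl ether are inert.

Step 13
Reactants: 17 ketone
Product: 19 (13R)-8β-acetoxy-9α,13:15,16-diepoxy-15-hydroxylabdan-7-one, via hydroxy aldehyde 18 (not isolated)
Conditions: 1 M aq. HCl, THF, rt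
Reagents that add atoms: water, O
Why: Aqueous acid cleaves the primary silyl ether and hydrolyses the dimethyl acetal, and the γ-hydroxy aldehyde closes to the five-membered lactol (5-exo-trig hemiacetalisation).

Step 14
Reactants: 19 lactol
Product: 21 (13R)-8β-acetoxy-9α,13:15,16-diepoxylabd-14-en-7-one (CNP0165143.1), via 15-O-mesylate 20 (not isolated)
Conditions: MsCl, Et3N, CH2Cl2, −20 °C → reflux
Reagents that add atoms: none
Why: Mesylation of the anomeric hydroxyl and amine-promoted loss of methanesulfonate through the oxocarbenium ion give the 2,3-dihydrofuran (glycal-type lactol dehydration); only C14 carries hydrogens next to C15, so the enol ether can form in one direction only.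

**Compound list**

1 | (+)-sclareolide | C[C@]12CCCC(C)(C)[C@@H]1CC[C@@]1(C)OC(=O)C[C@H]21 | starting material
2 | 11α-phenylselanylsclareolide | C[C@]12CCCC(C)(C)[C@@H]1CC[C@@]1(C)OC(=O)[C@@H]([Se]c3ccccc3)[C@H]21 | intermediate
3 | 9(11)-dehydrosclareolide (8α,12-epoxy-13,14,15,16-tetranorlabd-9(11)-en-12-one) | C[C@]12CCCC(C)(C)[C@@H]1CC[C@@]1(C)OC(=O)C=C21 | intermediate
4 | 8α,12-epoxy-13,14,15,16-tetranorlabd-9(11)-en-12-ol (lactol, C12 epimers) | C[C@]12CCCC(C)(C)[C@@H]1CC[C@@]1(C)OC(O)C=C21 | intermediate
5 | (9(11)E)-13,14,15,16-tetranorlabda-7,9(11)-dien-12-al (C12 cis to C8) | C[C@]12CCCC(C)(C)[C@@H]1CC=C(C)/C2=C\C=O | intermediate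
6 | triethyl phosphonoacetate | CCOC(=O)CP(=O)(OCC)OCC | starting material
7 | bromoacetaldehyde dimethyl acetal | COC(CBr)OC | starting material
8 | ethyl 2-(diethoxyphosphoryl)-4,4-dimethoxybutanoate (racemic) | CCOC(=O)C(CC(OC)OC)P(=O)(OCC)OCC | intermediate
9 | ethyl (9(11)E,12E)-15,15-dimethoxylabda-7,9(11),12-trien-16-oate | C[C@]12CCCC(C)(C)[C@@H]1CC=C(C)/C2=C\C=C(/CC(OC)OC)C(=O)OCC | intermediate
10 | (9(11)E,12E)-15,15-dimethoxylabda-7,9(11),12-trien-16-ol | C[C@]12CCCC(C)(C)[C@@H]1CC=C(C)/C2=C\C=C(/CC(OC)OC)CO | intermediate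
11 | (12R,13R)-12,13-epoxy-15,15-dimethoxylabda-7,9(11)-dien-16-ol | C[C@]12CCCC(C)(C)[C@@H]1CC=C(C)/C2=C\[C@H]3O[C@]3(CC(OC)OC)CO | intermediate
12 | (12R,13R)-16-(tert-butyldimethylsilyloxy)-12,13-epoxy-15,15-dimethoxylabda-7,9(11)-diene | C[C@]12CCCC(C)(C)[C@@H]1CC=C(C)/C2=C\[C@H]3O[C@]3(CC(OC)OC)CO[Si](C)(C)C(C)(C)C | intermediate
13 | (13S)-16-(tert-butyldimethylsilyloxy)-9α,13-epoxy-15,15-dimethoxylabda-7,11-diene | C[C@]12CCCC(C)(C)[C@@H]1CC=C(C)[C@]23C=C[C@@](CC(OC)OC)(CO[Si](C)(C)C(C)(C)C)O3 | intermediate
14 | (13R)-16-(tert-butyldimethylsilyloxy)-9α,13-epoxy-15,15-dimethoxylabd-7-ene | C[C@]12CCCC(C)(C)[C@@H]1CC=C(C)[C@]23CC[C@@](CC(OC)OC)(CO[Si](C)(C)C(C)(C)C)O3 | intermediate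
15 | (13R)-16-(tert-butyldimethylsilyloxy)-7α,8α:9α,13-diepoxy-15,15-dimethoxylabdane | C[C@]12CCCC(C)(C)[C@@H]1C[C@H]4O[C@@]4(C)[C@]23CC[C@@](CC(OC)OC)(CO[Si](C)(C)C(C)(C)C)O3 | intermediate
16 | (13R)-8β-acetoxy-16-(tert-butyldimethylsilyloxy)-9α,13-epoxy-15,15-dimethoxylabdan-7α-ol | C[C@]12CCCC(C)(C)[C@@H]1C[C@@H](O)[C@](C)(OC(C)=O)[C@]23CC[C@@](CC(OC)OC)(CO[Si](C)(C)C(C)(C)C)O3 | intermediate
17 | (13R)-8β-acetoxy-16-(tert-butyldimethylsilyloxy)-9α,13-epoxy-15,15-dimethoxylabdan-7-one | C[C@]12CCCC(C)(C)[C@@H]1CC(=O)[C@](C)(OC(C)=O)[C@]23CC[C@@](CC(OC)OC)(CO[Si](C)(C)C(C)(C)C)O3 | intermediate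
18 | (13R)-8β-acetoxy-9α,13-epoxy-16-hydroxy-7-oxolabdan-15-al | C[C@]12CCCC(C)(C)[C@@H]1CC(=O)[C@](C)(OC(C)=O)[C@]23CC[C@@](CC=O)(CO)O3 | intermediate
19 | (13R)-8β-acetoxy-9α,13:15,16-diepoxy-15-hydroxylabdan-7-one (lactol, C15 epimers) | C[C@]12CCCC(C)(C)[C@@H]1CC(=O)[C@](C)(OC(C)=O)[C@]23CC[C@]4(CC(O)OC4)O3 | intermediate
20 | (13R)-8β-acetoxy-9α,13:15,16-diepoxy-15-(methanesulfonyloxy)labdan-7-one | C[C@]12CCCC(C)(C)[C@@H]1CC(=O)[C@](C)(OC(C)=O)[C@]23CC[C@]4(CC(OS(C)(=O)=O)OC4)O3 | intermediate
21 | (13R)-8β-acetoxy-9α,13:15,16-diepoxylabd-14-en-7-one (CNP0165143.1) | C[C@]12CCCC(C)(C)[C@@H]1CC(=O)[C@](C)(OC(C)=O)[C@]23CC[C@]4(C=COC4)O3 | target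

**Step count**

Total: 14 steps. Longest linear sequence: 13 steps (steps 1, 2 and 4–14, from sclareolide).

**Steps most likely to fail**

Step 8. The hindered pentadienyl cation may lose a proton from C6, close at C7, or fail to recombine with the tertiary alkoxide. The fallback sets out from 11 and returns at 14. DIBAL-H should open the 2,3-epoxy alcohol 11 by hydride delivery to the allylic C12 and give (13R)-15,15-dimethoxylabda-7,9(11)-diene-13,16-diol F1. TBSCl and imidazole silylate the primary hydroxyl to give (13R)-16-(tert-butyldimethylsilyloxy)-15,15-dimethoxylabda-7,9(11)-dien-13-ol F2. Catalytic CSA in CH2Cl2 then protonates the diene at C11, and the tertiary 13-hydroxyl traps the allyl cation at C9 from the α-face (5-exo cycloetherification), which gives 14 directly.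

Step 10 (with step 11). The axial oxygen on C9 may erode the facial selectivity of the epoxidation, and the acetolysis may be diverted to elimination or hydride shift. The fallback sets out from 14 and returns at 17. Woodward–Prévost hydroxyacetoxylation (I2, AgOAc, AcOH, then water) forms the iodonium reversibly. Only the α-iodonium can be opened diaxially by acetate at the tertiary C8. The 7α-iodide is then displaced by the neighbouring acetate, and hydrolysis of the dioxolanylium ion should leave the axial tertiary ester, (13R)-8β-acetoxy-16-(tert-butyldimethylsilyloxy)-9α,13-epoxy-15,15-dimethoxylabdan-7β-ol F3. TPAP/NMO oxidation of F3 gives 17.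

Step 2. The dehydration may give the exocyclic C8=C17 isomer or degrade the sensitive lactol and dienal. The fallback sets out from 3 and returns at 5. Hot methanolic H2SO4 ionises the tertiary lactone C8–O bond, and elimination under equilibrating conditions with esterification should give methyl (9(11)E)-13,14,15,16-tetranorlabda-7,9(11)-dien-12-oate F4. DIBAL-H reduces it to (9(11)E)-13,14,15,16-tetranorlabda-7,9(11)-dien-12-ol F5, and MnO2 oxidises the allylic alcohol to 5.

Further compounds
F1 | step 8 | (13R)-15,15-dimethoxylabda-7,9(11)-diene-13,16-diol | C[C@]12CCCC(C)(C)[C@@H]1CC=C(C)/C2=C\C[C@@](O)(CC(OC)OC)CO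
F2 | step 8 | (13R)-16-(tert-butyldimethylsilyloxy)-15,15-dimethoxylabda-7,9(11)-dien-13-ol | C[C@]12CCCC(C)(C)[C@@H]1CC=C(C)/C2=C\C[C@@](O)(CC(OC)OC)CO[Si](C)(C)C(C)(C)C
F3 | step 10 | (13R)-8β-acetoxy-16-(tert-butyldimethylsilyloxy)-9α,13-epoxy-15,15-dimethoxylabdan-7β-ol | C[C@]12CCCC(C)(C)[C@@H]1C[C@H](O)[C@](C)(OC(C)=O)[C@]23CC[C@@](CC(OC)OC)(CO[Si](C)(C)C(C)(C)C)O3
F4 | step 2 | methyl (9(11)E)-13,14,15,16-tetranorlabda-7,9(11)-dien-12-oate | C[C@]12CCCC(C)(C)[C@@H]1CC=C(C)/C2=C\C(=O)OC
F5 | step 2 | (9(11)E)-13,14,15,16-tetranorlabda-7,9(11)-dien-12-ol | C[C@]12CCCC(C)(C)[C@@H]1CC=C(C)/C2=C\CO
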